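**Retrosynthetic overview**

- The strategy rests on the C3–C4 ethano unit of ring C, which carries ring B (C1') on C3 and ring A (C4a) on C4. A vinylboron two-carbon linchpin can therefore accept both aryl groups in one operation and keep boron on C3.
- Ring C is opened at O1–C2 (Mitsunobu etherification), and C2 is removed as a CH2 unit inserted into the C3–B bond (Matteson homologation, retention).
- The remaining C3–C1' and C4–C4a bonds are cut together by an enantioselective three-component conjunctive coupling of a ring B aryllithium, vinylboronic acid pinacol ester and a ring A aryl bromide. This sets C3 as (S).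
- The ring B bromide comes from 2,6-dimethoxyphenol (silylation, bromination, γ-selective prenyl coupling, second bromination). The ring A bromide comes from 4-bromoresorcinol (silyl at the future O7, MOM at the future O1).
- Rings A and B are bought as arenes; ring C is the only ring formed, in step 11, after which both silyl ethers are removed.

Key step: step 7

Assumption: the ligand enantiomer for step 7 is specified by its outcome, the (S) configuration at the boron-bearing carbon, because the sense of induction is assigned by analogy and both ligand enantiomers are available.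

**Route**

Step 1
Reactants: 1 2,6-dimethoxyphenol
Product: 2 (2,6-dimethoxyphenoxy)triisopropylsilane
Conditions: TIPSCl, imidazole, DMF, rt
Reagents that add atoms: chlorotriisopropylsilane (TIPSCl), CC(C)[Si](Cl)(C(C)C)C(C)C
Why: O-Silylation of a phenol with a silyl chloride and imidazole is routine, and the bulky silyl ether, twisted out of the ring plane by its two methoxy neighbours, later keeps electrophiles away from C4 and tolerates organolithium and aqueous base steps.

Step 2
Reactants: 2 (2,6-dimethoxyphenoxy)triisopropylsilane
Product: 3 (3-bromo-2,6-dimethoxyphenoxy)triisopropylsilane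
Conditions: NBS (1.0 equiv), MeCN, 0 °C → rt
Reagents that add atoms: N-bromosuccinimide (NBS), O=C1CCC(=O)N1Br
Why: Electrophilic aromatic bromination should go to C3, ortho to one methoxy group and para to the other, because the twisted silyloxy group activates its own para position only weakly, and the first bromine slows a second substitution.

Step 3
Reactants: 3 (3-bromo-2,6-dimethoxyphenoxy)triisopropylsilane; 4 3-methyl-2-butenylboronic acid pinacol ester
Product: 5 [2,6-dimethoxy-3-(2-methylbut-3-en-2-yl)phenoxy]triisopropylsilane
Conditions: Pd(OAc)2 (3 mol%), SPhos (2-dicyclohexylphosphino-2',6'-dimethoxybiphenyl, 6 mol%; ligand chosen for γ-selectivity), aq K3PO4, THF, 40 °C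
Reagents that add atoms: none
Why: Suzuki–Miyaura coupling of 3,3-disubstituted allylboronates is known to give either regioisomer under ligand control: SE2' transmetalation places palladium on the tertiary carbon, and a ligand that makes reductive elimination faster than σ–π–σ isomerisation delivers the 1,1-dimethylallyl (γ) product.

Step 4
Reactants: 5 [2,6-dimethoxy-3-(2-methylbut-3-en-2-yl)phenoxy]triisopropylsilane
Product: 6 [3-bromo-2,6-dimethoxy-5-(2-methylbut-3-en-2-yl)phenoxy]triisopropylsilane (ring B bromide)
Conditions: NBS (1.05 equiv), MeCN, 0 °C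
Reagents that add atoms: N-bromosuccinimide (NBS), O=C1CCC(=O)N1Br
Why: Electrophilic aromatic bromination should go to the free position ortho to a methoxy group, since the other free position is shielded by the neighbouring quaternary carbon and is para only to the twisted silyloxy group, and the isolated monosubstituted alkene reacts with NBS far more slowly than the trioxygenated ring when no nucleophilic cosolvent is present.

Step 5
Reactants: 7 4-bromoresorcinol
Product: 8 2-bromo-5-(triisopropylsilyloxy)phenol
Conditions: TIPSCl (1.0 equiv), imidazole, CH2Cl2, 0 °C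
Reagents that add atoms: chlorotriisopropylsilane (TIPSCl), CC(C)[Si](Cl)(C(C)C)C(C)C
Why: Site-selective silylation under steric control: the hydroxyl para to bromine is unhindered, whereas the one ortho to bromine is shielded and weakly hydrogen-bonded to the halogen, so one equivalent of the bulky silyl chloride should take the para hydroxyl (the future O7).

Step 6
Reactants: 8 2-bromo-5-(triisopropylsilyloxy)phenol
Product: 9 [4-bromo-3-(methoxymethoxy)phenoxy]triisopropylsilane (ring A bromide)
Conditions: MOMCl, i-Pr2NEt, CH2Cl2, 0 °C → rt
Reagents that add atoms: chloromethyl methyl ether (MOMCl), COCCl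
Why: O-Alkylation of the remaining phenol with chloromethyl methyl ether and a hindered amine (MOM acetal protection of the future O1) is routine and leaves the aryl silyl ether and the aryl bromide untouched.

Step 7
Reactants: 6 ring B bromide; 10 vinylboronic acid pinacol ester; 9 ring A bromide
Product: 13 (S)-configured secondary benzylic pinacol boronic ester, via ring B aryllithium 11 (not isolated), via lithium vinylborate complex 12 (not isolated)
Conditions: 6, t-BuLi (2 equiv), Et2O, −78 °C; 10, −78 °C → rt; then KOTf (potassium trifluoromethanesulfonate), Pd(OAc)2 (cat.), MandyPhos ligand (1,1'-bis(diphenylphosphino)-2,2'-bis[α-(dimethylamino)benzyl]ferrocene, enantiomer giving the (S) product, cat.), 9, THF, 60 °C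
Reagents that add atoms: none
Why: Bromine–lithium exchange on 6 gives aryllithium 11, which adds to boron of 10 to form ate complex 12; zerovalent palladium formed from Pd(OAc)2 and the bisphosphine inserts into the C–Br bond of 9, triflate replaces bromide to leave a cationic divalent arylpalladium, this coordinates the vinyl group of 12 and provokes a 1,2-shift of ring B from boron to the α-carbon anti to the metal, and reductive elimination joins the β-carbon (C4) to C4a. The closest known reaction is the palladium-catalysed enantioselective conjunctive cross-coupling of vinylboron ate complexes with aryl electrophiles, which is established for aryl migrating groups, pinacol boronates and aryl bromides when a triflate salt is present. No ring is closed: the step forms the two skeletal bonds C3–C1' and C4–C4a and leaves boron on C3. The C3 stereocentre is set by the chiral ferrocenyl bisphosphine, which selects the alkene face bound by palladium during the metallate shift, and the ligand enantiomer is chosen to give the (S) boronic ester. The step needs the conjunctive pathway to outrun direct Suzuki transfer of ring B or vinyl from boron to palladium; this is secured by the cationic palladium centre, kept free of bromide by KOTf, and by the hindered, ortho-methoxy-flanked ring B, which transmetalates slowly. The hindered, unactivated vinyl group of the dimethylallyl side chain should not compete with the electron-rich vinylborate for palladium, and the silyl ethers and the acetal are inert.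

Step 8
Reactants: 13 (S)-configured secondary benzylic pinacol boronic ester
Product: 15 (S)-homologated primary pinacol boronic ester, via lithium chloromethylborate complex 14 (not isolated)
Conditions: BrCH2Cl, n-BuLi, THF, −78 °C → rt
Reagents that add atoms: bromochloromethane, ClCBr
Why: Matteson homologation: chloromethyllithium formed by bromine–lithium exchange adds to boron, and on warming the secondary benzylic carbon migrates to the CH2 group with loss of chloride and with retention at C3, so the (S) centre is carried over and C2 is in place.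

Step 9
Reactants: 15 (S)-homologated primary pinacol boronic ester
Product: 16 (2S)-2-(ring B aryl)-3-(ring A aryl)propan-1-ol
Conditions: NaBO3·4H2O, THF/H2O, rt
Reagents that add atoms: sodium perborate (NaBO3, used as NaBO3·4H2O), [Na+].[O-]B1OO1
Why: Oxidation of the primary C–B bond by perborate (peroxide attack on boron, then 1,2-shift of carbon to oxygen) is mild enough for the aryl silyl ethers, the acetal and the alkene and does not touch the stereocentre.

Step 10
Reactants: 16 (2S)-2-(ring B aryl)-3-(ring A aryl)propan-1-ol
Product: 17 2-[(2S)-2-(ring B aryl)-3-hydroxypropyl]-5-(triisopropylsilyloxy)phenol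
Conditions: conc. HCl (cat.), MeOH/THF, rt → 40 °C
Reagents that add atoms: none
Why: Acid-catalysed acetal exchange with methanol removes the phenolic MOM group, while aryl triisopropylsilyl ethers, the primary alcohol and the monosubstituted alkene are stable to dilute acid at this temperature.

Step 11
Reactants: 17 2-[(2S)-2-(ring B aryl)-3-hydroxypropyl]-5-(triisopropylsilyloxy)phenol
Product: 18 (3S)-isoflavan bis(triisopropylsilyl) ether
Conditions: PPh3, DIAD, THF (0.02 M), 0 °C → rt
Reagents that add atoms: none
Why: Intramolecular Mitsunobu etherification: the alkoxyphosphonium at C2 is displaced by the only free phenoxide (O1) in a 6-exo-tet closure that forms ring C, and because the reacting carbon is a CH2 group the C3 centre is unaffected.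

Step 12
Reactants: 18 (3S)-isoflavan bis(triisopropylsilyl) ether
Product: 19 (3S)-3-[3-hydroxy-2,4-dimethoxy-5-(2-methylbut-3-en-2-yl)phenyl]-3,4-dihydro-2H-chromen-7-ol (target)
Conditions: Bu4NF, AcOH, THF, 0 °C → rt
Reagents that add atoms: none
Why: Fluoride cleaves both aryl Si–O bonds, driven by the strength of the Si–F bond, and the acetic acid buffer keeps the electron-rich phenols protonated, with no effect on the stereocentre or the alkene.

**Compound list**

1 | 2,6-dimethoxyphenol | COc1cccc(OC)c1O | starting material
2 | (2,6-dimethoxyphenoxy)triisopropylsilane | COc1cccc(OC)c1O[Si](C(C)C)(C(C)C)C(C)C | intermediate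
3 | (3-bromo-2,6-dimethoxyphenoxy)triisopropylsilane | COc1ccc(Br)c(OC)c1O[Si](C(C)C)(C(C)C)C(C)C | intermediate
4 | 3-methyl-2-butenylboronic acid pinacol ester | CC(C)=CCB1OC(C)(C)C(C)(C)O1 | starting material
5 | [2,6-dimethoxy-3-(2-methylbut-3-en-2-yl)phenoxy]triisopropylsilane | C=CC(C)(C)c1ccc(OC)c(O[Si](C(C)C)(C(C)C)C(C)C)c1OC | intermediate
6 | [3-bromo-2,6-dimethoxy-5-(2-methylbut-3-en-2-yl)phenoxy]triisopropylsilane (ring B bromide) | C=CC(C)(C)c1cc(Br)c(OC)c(O[Si](C(C)C)(C(C)C)C(C)C)c1OC | intermediate
7 | 4-bromoresorcinol (4-bromobenzene-1,3-diol) | Oc1ccc(Br)c(O)c1 | starting material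
8 | 2-bromo-5-(triisopropylsilyloxy)phenol | Oc1cc(O[Si](C(C)C)(C(C)C)C(C)C)ccc1Br | intermediate
9 | [4-bromo-3-(methoxymethoxy)phenoxy]triisopropylsilane (ring A bromide) | COCOc1cc(O[Si](C(C)C)(C(C)C)C(C)C)ccc1Br | intermediate
10 | vinylboronic acid pinacol ester | C=CB1OC(C)(C)C(C)(C)O1 | starting material
11 | [2,4-dimethoxy-5-(2-methylbut-3-en-2-yl)-3-(triisopropylsilyloxy)phenyl]lithium (ring B aryllithium) | [Li]c1cc(C(C)(C)C=C)c(OC)c(O[Si](C(C)C)(C(C)C)C(C)C)c1OC | intermediate
12 | lithium [2,4-dimethoxy-5-(2-methylbut-3-en-2-yl)-3-(triisopropylsilyloxy)phenyl](ethenyl)(pinacolato)borate | [Li+].C=C[B-]1(OC(C)(C)C(C)(C)O1)c1cc(C(C)(C)C=C)c(OC)c(O[Si](C(C)C)(C(C)C)C(C)C)c1OC | intermediate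
13 | 2-[(1S)-1-[2,4-dimethoxy-5-(2-methylbut-3-en-2-yl)-3-(triisopropylsilyloxy)phenyl]-2-[2-(methoxymethoxy)-4-(triisopropylsilyloxy)phenyl]ethyl]-4,4,5,5-tetramethyl-1,3,2-dioxaborolane | CC1(C)OB(OC1(C)C)[C@H](c1cc(C(C)(C)C=C)c(OC)c(O[Si](C(C)C)(C(C)C)C(C)C)c1OC)Cc1ccc(O[Si](C(C)C)(C(C)C)C(C)C)cc1OCOC | intermediate
14 | lithium (chloromethyl)[(1S)-1-(ring B aryl)-2-(ring A aryl)ethyl](pinacolato)borate, aryl groups as in 13 | [Li+].ClC[B-]1(OC(C)(C)C(C)(C)O1)[C@H](c1cc(C(C)(C)C=C)c(OC)c(O[Si](C(C)C)(C(C)C)C(C)C)c1OC)Cc1ccc(O[Si](C(C)C)(C(C)C)C(C)C)cc1OCOC | intermediate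
15 | 2-[(2S)-2-[2,4-dimethoxy-5-(2-methylbut-3-en-2-yl)-3-(triisopropylsilyloxy)phenyl]-3-[2-(methoxymethoxy)-4-(triisopropylsilyloxy)phenyl]propyl]-4,4,5,5-tetramethyl-1,3,2-dioxaborolane | CC1(C)OB(OC1(C)C)C[C@H](c1cc(C(C)(C)C=C)c(OC)c(O[Si](C(C)C)(C(C)C)C(C)C)c1OC)Cc1ccc(O[Si](C(C)C)(C(C)C)C(C)C)cc1OCOC | intermediate
16 | (2S)-2-[2,4-dimethoxy-5-(2-methylbut-3-en-2-yl)-3-(triisopropylsilyloxy)phenyl]-3-[2-(methoxymethoxy)-4-(triisopropylsilyloxy)phenyl]propan-1-ol | OC[C@H](c1cc(C(C)(C)C=C)c(OC)c(O[Si](C(C)C)(C(C)C)C(C)C)c1OC)Cc1ccc(O[Si](C(C)C)(C(C)C)C(C)C)cc1OCOC | intermediate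
17 | 2-[(2S)-2-[2,4-dimethoxy-5-(2-methylbut-3-en-2-yl)-3-(triisopropylsilyloxy)phenyl]-3-hydroxypropyl]-5-(triisopropylsilyloxy)phenol | OC[C@H](c1cc(C(C)(C)C=C)c(OC)c(O[Si](C(C)C)(C(C)C)C(C)C)c1OC)Cc1ccc(O[Si](C(C)C)(C(C)C)C(C)C)cc1O | intermediate
18 | triisopropyl{[(3S)-3-[2,4-dimethoxy-5-(2-methylbut-3-en-2-yl)-3-(triisopropylsilyloxy)phenyl]-3,4-dihydro-2H-chromen-7-yl]oxy}silane | C=CC(C)(C)c1cc([C@H]2COc3cc(O[Si](C(C)C)(C(C)C)C(C)C)ccc3C2)c(OC)c(O[Si](C(C)C)(C(C)C)C(C)C)c1OC | intermediate
19 | (3S)-3-[3-hydroxy-2,4-dimethoxy-5-(2-methylbut-3-en-2-yl)phenyl]-3,4-dihydro-2H-chromen-7-ol | C=CC(C)(C)c1cc([C@H]2COc3cc(O)ccc3C2)c(OC)c(O)c1OC | target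

**Step count**

Total: 12 steps. Longest linear sequence: 10 steps (steps 1–4 and 7–12, from 2,6-dimethoxyphenol).

**Steps most likely to fail**

1. Step 7 (key step). Oxidative addition into the electron-rich, ortho-alkoxy bromide 9 and alkene binding may be slow. Direct transfer of ring B or of the vinyl group from boron to palladium would then compete with the metallate shift, residual bromide could stall the catalyst, and face selectivity could drop with the ortho-methoxy migrating group. The fallback sets out from 9 and 6 and returns at 13, using carbamate lithiation–borylation, in which the stereocentre is set by a chiral diamine instead of palladium.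
   - Bromine–lithium exchange on 9 (t-BuLi, THF, −78 °C) and opening of oxirane (BF3·OEt2) should give 2-[2-(methoxymethoxy)-4-(triisopropylsilyloxy)phenyl]ethanol F1.
   - Acylation with N,N-diisopropylcarbamoyl chloride (Et3N, CH2Cl2, reflux) should give the corresponding N,N-diisopropylcarbamate F2.
   - Separately, 6 is lithiated (t-BuLi, Et2O, −78 °C) and quenched with 2-isopropoxy-4,4,5,5-tetramethyl-1,3,2-dioxaborolane to give the ring B arylboronic acid pinacol ester F3.
   - Deprotonation of F2 with s-BuLi and (+)-sparteine (the enantiomer expected to remove the pro-R hydrogen; Et2O, −78 °C), addition of F3, and warming with MgBr2·OEt2 should induce 1,2-migration of ring B with loss of the carbamate and give 13.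

2. Step 3. The tertiary σ-allylpalladium next to an ortho-methoxy group may isomerise to the primary allyl before reductive elimination, giving the linear prenyl arene, or the congested coupling may stall. The fallback sets out from 3 and returns at 5, building the quaternary benzylic carbon by enolate arylation.
   - Palladium-catalysed α-arylation of 2-methylpropanal with 3 (Pd(OAc)2, rac-BINAP, Cs2CO3, dioxane, 80 °C) should give 2-[2,4-dimethoxy-3-(triisopropylsilyloxy)phenyl]-2-methylpropanal F4.
   - Wittig methylenation (Ph3PCH3Br, KOt-Bu, THF, 0 °C → rt) then converts the aldehyde of F4 into the vinyl group of 5.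

3. Step 8. Chloromethyllithium may decompose before it is captured by the hindered secondary boronic ester, migration of the congested benzylic carbon may be slow, and the less hindered product may take up a second CH2 unit. The fallback sets out from 13 and returns at 15 by a two-stage homologation through an isolable halide.
   - Preformed LiCHCl2 (CH2Cl2, n-BuLi, THF, −100 °C) adds to 13, and ZnCl2 on warming drives the migration with retention to give the α-chloroboronic ester F5, as a mixture of epimers at the CHCl carbon that is of no consequence. F5 resists a second insertion.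
   - LiBHEt3 (THF, −78 °C → rt) then adds to boron, and a 1,2-hydride shift displaces chloride to give 15.

**Further compounds**

F1 | step 7 | 2-[2-(methoxymethoxy)-4-(triisopropylsilyloxy)phenyl]ethanol | OCCc1ccc(O[Si](C(C)C)(C(C)C)C(C)C)cc1OCOC
F2 | step 7 | 2-[2-(methoxymethoxy)-4-(triisopropylsilyloxy)phenyl]ethyl N,N-diisopropylcarbamate | CC(C)N(C(C)C)C(=O)OCCc1ccc(O[Si](C(C)C)(C(C)C)C(C)C)cc1OCOC
F3 | step 7 | 2-[2,4-dimethoxy-5-(2-methylbut-3-en-2-yl)-3-(triisopropylsilyloxy)phenyl]-4,4,5,5-tetramethyl-1,3,2-dioxaborolane | C=CC(C)(C)c1cc(B2OC(C)(C)C(C)(C)O2)c(OC)c(O[Si](C(C)C)(C(C)C)C(C)C)c1OC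
F4 | step 3 | 2-[2,4-dimethoxy-3-(triisopropylsilyloxy)phenyl]-2-methylpropanal | O=CC(C)(C)c1ccc(OC)c(O[Si](C(C)C)(C(C)C)C(C)C)c1OC
F5 | step 8 | 2-[(2S)-1-chloro-2-[2,4-dimethoxy-5-(2-methylbut-3-en-2-yl)-3-(triisopropylsilyloxy)phenyl]-3-[2-(methoxymethoxy)-4-(triisopropylsilyloxy)phenyl]propyl]-4,4,5,5-tetramethyl-1,3,2-dioxaborolane (both epimers at C1) | CC1(C)OB(OC1(C)C)C(Cl)[C@H](c1cc(C(C)(C)C=C)c(OC)c(O[Si](C(C)C)(C(C)C)C(C)C)c1OC)Cc1ccc(O[Si](C(C)C)(C(C)C)C(C)C)cc1OCOC
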